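## Retrosynthetic overview
1. Target ⇒ desilylation, O6–C12 oxidative lactonisation and C12 allylic hydroxylation of a 6-hydroxy-7-isopropenyl cyclodecenone. This is the order germacrene A → acid → 6-hydroxylation → lactone.
2. Ten-membered ring ⇒ C6–C7 carbonyl-ene closure of an acyclic farnesal-type (Z)-enal onto its unactivated prenyl end. It copies the farnesyl C1→C10 closure with loss of a methyl proton.
3. Acyclic chain ⇒ C2–C3 boron aldol of a methyl ketone (C1, C2, C7–C14) with (Z)-4,4-dimethoxy-2-methylbut-2-enal (C3–C6, C15).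
4. Methyl ketone ⇒ mesityl oxide + methyl pyruvate (Mukaiyama aldol sets C10, CBS reduction sets C8) + MeLi + isovaleryl chloride.
5. Ring order: carbocycle first, γ-lactone second.

Assumption: germacrane numbering is used throughout (C1 ketone, C3 carbinol, C4=C5, C6 lactone carbinol, C7, C8 ester carbinol, C10 tertiary carbinol, C11–C13 methylene-lactone carbons). The target is then (3R,4Z,6R,7R,8R,10R).

## Route

Step 1
Reactants: 1 mesityl oxide (4-methylpent-3-en-2-one)
Product: 3 4-methyl-2-(triethylsilyloxy)penta-1,3-diene, via lithium dienolate 2 (not isolated)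
Conditions: LiN(iPr)2 (1.05 equiv, commercial solution), THF, −78 °C; Et3SiCl, −78 °C to rt
Reagents that add atoms: chlorotriethylsilane CC[Si](Cl)(CC)CC
Why: Kinetic deprotonation of the enone at the alpha-prime methyl group followed by O-silylation (silyl enol ether formation) gives the cross-conjugated 2-silyloxydiene; no stereocentre is made.

Step 2
Reactants: 3 4-methyl-2-(triethylsilyloxy)penta-1,3-diene; 4 methyl pyruvate
Product: 5 methyl (2R)-2,6-dimethyl-4-oxo-2-(triethylsilyloxy)hept-5-enoate
Conditions: Cu(OTf)2 (10 mol %), 2,2'-(propane-2,2-diyl)bis[(4R)-4-tert-butyl-4,5-dihydro-1,3-oxazole] (11 mol %), THF, −78 °C; filtration through silica, no acid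
Reagents that add atoms: none
Why: Catalytic enantioselective Mukaiyama aldol addition in which pyruvate chelates the square-planar copper bis(oxazoline) complex, the (R,R)-ligand (antipode of the one that gives S adducts) leaves only the Re face of the ketone open and so sets C10 as R, and silyl transfer to the aldolate leaves the tertiary alcohol already protected.

Step 3
Reactants: 5 methyl (2R)-2,6-dimethyl-4-oxo-2-(triethylsilyloxy)hept-5-enoate
Product: 6 methyl (2R,4R)-4-hydroxy-2,6-dimethyl-2-(triethylsilyloxy)hept-5-enoate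
Conditions: (3aS)-1-methyl-3,3-diphenyltetrahydro-1H,3H-pyrrolo[1,2-c][1,3,2]oxazaborole ((S)-Me-CBS, 20 mol %), catecholborane (1.5 equiv), toluene, −78 °C; MeOH, then aq. NaHCO3
Reagents that add atoms: none
Why: Corey–Bakshi–Shibata reduction in which the enone binds with its alkenyl arm as the large group, so the (S)-catalyst delivers hydride 1,2 and gives the 8R allylic alcohol under reagent control, while ester and silyl ether are inert to catecholborane.

Step 4
Reactants: 6 methyl (2R,4R)-4-hydroxy-2,6-dimethyl-2-(triethylsilyloxy)hept-5-enoate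
Product: 8 (3R,5R)-5-hydroxy-3,7-dimethyl-3-(triethylsilyloxy)oct-6-en-2-one (in equilibrium with its cyclic hemiketal), via lactone 7 (not isolated)
Conditions: MeLi (1.0 equiv), THF, −78 to 0 °C; recool to −78 °C, MeLi (1.1 equiv); AcOH (2.2 equiv), −78 °C
Reagents that add atoms: methyllithium [Li]C
Why: The lithium alkoxide closes to γ-lactone 7 (5-exo acyl substitution helped by the quaternary C10), and the lactone takes up only one MeLi because the lactolate survives at −78 °C (mono-addition of an organolithium to a lactone); the cold acid quench forestalls silyl migration and no stereocentre is touched.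

Step 5
Reactants: 8 (3R,5R)-5-hydroxy-3,7-dimethyl-3-(triethylsilyloxy)oct-6-en-2-one; 9 isovaleryl chloride (3-methylbutanoyl chloride)
Product: 10 (4R,6R)-2,6-dimethyl-7-oxo-6-(triethylsilyloxy)oct-2-en-4-yl 3-methylbutanoate
Conditions: pyridine, 4-(dimethylamino)pyridine (10 mol %), CH2Cl2, 0 °C to rt
Reagents that add atoms: none
Why: Nucleophile-catalysed esterification of the only accessible hydroxyl; the very hindered hemiketal OH is not acylated and drains through the open hydroxy ketone, and C8 keeps its configuration because its C–O bond is not broken.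

Step 6
Reactants: 11 ethyl 2-(diphenoxyphosphoryl)propanoate; 12 2,2-dimethoxyacetaldehyde (anhydrous)
Product: 14 ethyl (2Z)-4,4-dimethoxy-2-methylbut-2-enoate, via phosphonate carbanion 13 (not isolated)
Conditions: NaH, THF, 0 °C; 12, −78 to 0 °C
Reagents that add atoms: none
Why: Ando-type Z-selective Horner–Wadsworth–Emmons olefination in which the electron-poor diaryl phosphonate collapses from the kinetic adduct faster than it equilibrates, putting the ester (C3) cis to C6 and fixing the 4Z geometry of the target.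

Step 7
Reactants: 14 ethyl (2Z)-4,4-dimethoxy-2-methylbut-2-enoate
Product: 15 (2Z)-4,4-dimethoxy-2-methylbut-2-en-1-ol
Conditions: iBu2AlH (2.2 equiv), CH2Cl2, −78 °C; aq. KNaC4H4O6 (potassium sodium tartrate)
Reagents that add atoms: none
Why: 1,2-Reduction of the enoate by an aluminium hydride with a non-acidic work-up leaves acetal and Z-alkene untouched and avoids closure to the 2-methoxy-2,5-dihydrofuran.

Step 8
Reactants: 15 (2Z)-4,4-dimethoxy-2-methylbut-2-en-1-ol
Product: 16 (2Z)-4,4-dimethoxy-2-methylbut-2-enal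
Conditions: MnO2 (excess), CH2Cl2, rt, dark; used at once
Reagents that add atoms: none
Why: Heterogeneous MnO2 oxidation of an allylic alcohol runs under neutral conditions, so the isomerisation-prone Z-enal is obtained with its geometry intact.

Step 9
Reactants: 10 (4R,6R)-2,6-dimethyl-7-oxo-6-(triethylsilyloxy)oct-2-en-4-yl 3-methylbutanoate; 16 (2Z)-4,4-dimethoxy-2-methylbut-2-enal
Product: 19 (4R,6R,9R,10Z)-9-hydroxy-12,12-dimethoxy-2,6,10-trimethyl-7-oxo-6-(triethylsilyloxy)dodeca-2,10-dien-4-yl 3-methylbutanoate, via boron enolate 17 (not isolated), via boron aldolate 18 (not isolated)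
Conditions: (−)-Ipc2BCl (chlorodiisopinocampheylborane, 1.5 equiv), Et3N (2 equiv), Et2O, 0 °C; 16, −78 to −20 °C; MeOH, pH 7 buffer (NaH2PO4/Na2HPO4), 30 % H2O2, 0 °C; crude used directly
Reagents that add atoms: none
Why: Reagent-controlled boron aldol addition of a methyl ketone (Paterson aldol) in which only the C2 methyl can enolise, the borane/amine pair does not touch the esters, and the (−)-Ipc ligands steer the enolate to the Re face of the enal, which sets C3 as R.

Step 10
Reactants: 19 the aldol adduct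
Product: 21 (4R,6R,9R,10Z)-2,6,10-trimethyl-7,12-dioxo-6,9-bis(triethylsilyloxy)dodeca-2,10-dien-4-yl 3-methylbutanoate, via lutidinium salt 20 (not isolated)
Conditions: Et3SiOTf (3 equiv), 2,6-lutidine (4.5 equiv), CH2Cl2, −78 to 0 °C; then H2O, 0 °C
Reagents that add atoms: triethylsilyl triflate CC[Si](CC)(CC)OS(=O)(=O)C(F)(F)F; water O
Why: The silyl triflate first caps the C3 hydroxyl (silyl ether formation) before it can close onto the cis acetal, then turns the dimethyl acetal into pyridinium-type salt 20, which water cleaves to the aldehyde under almost neutral conditions, so silyl ethers, ester, β-silyloxy ketone and Z-alkene survive.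

Step 11
Reactants: 21 the acyclic (Z)-enal
Product: 23 (3R,4Z,6R,7S,8R,10R)-6-hydroxy-1-oxo-3,10-bis(triethylsilyloxy)germacra-4,11(13)-dien-8-yl 3-methylbutanoate (6α-OH, 7α-H, 8β-ester; 7S only through CIP priority), via aluminium alkoxide 22 (not isolated)
Conditions: Me2AlCl (2.5 equiv), CH2Cl2, −40 °C, 21 added by syringe pump over 12 h (final 1 mM), then −20 °C; aq. KNaC4H4O6
Reagents that add atoms: none
Why: Proposed new method: a ten-membered carbonyl-ene (Prins-type) macrocyclisation that copies the farnesyl C1→C10 closure and methyl deprotonation of germacrene A synthase, in which Me2AlCl binds the most basic carbonyl (the enal), the only nucleophilic alkene (C7=C11) attacks the Si face of C6 through a chair-like six-centre transition state as in the citronellal-to-isopulegol closure (O-6 and isopropenyl trans, 6R), allylic 1,3-strain with the cis methyl keeps H-8 in the alkene plane so that the seven-atom tether reaches C7 only on the face syn to O-8 with C8–C9 roughly anti to the new bond (7,8-cis), the silylated ketol cannot rearrange, and loss of CH4 traps the product as alkoxide 22; the closest known reaction type is the Lewis-acid-promoted ene macrocyclisation of conjugated aldehydes to twelve- to sixteen-membered rings.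

Step 12
Reactants: 23 the ene product
Product: 24 (3R,4Z,6R,7S,8R,10R)-6,12-dihydroxy-1-oxo-3,10-bis(triethylsilyloxy)germacra-4,11(13)-dien-8-yl 3-methylbutanoate
Conditions: SeO2 (0.5 equiv), tBuOOH (3 equiv, decane), CH2Cl2, 0 °C to rt
Reagents that add atoms: tert-butyl hydroperoxide CC(C)(C)OO; selenium dioxide O=[Se]=O (oxygen relay)
Why: Riley-type allylic oxidation (ene reaction, then 2,3-sigmatropic shift) in which C11=C13 is the only alkene not deactivated by two allylic C–O bonds and its methyl C–H reacts rather than the hindered, electron-poor C7–H, so oxygen enters at C12; any over-oxidised enal is carried into the next step.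

Step 13
Reactants: 24 the 6,12-diol
Product: 27 (3R,4Z,6R,7R,8R,10R)-1-oxo-3,10-bis(triethylsilyloxy)germacra-4,11(13)-dien-12,6-olid-8-yl 3-methylbutanoate, via hydroxy enal 25 (not isolated), via lactol 26 (not isolated)
Conditions: 2,2,6,6-tetramethylpiperidin-1-oxyl (TEMPO, 20 mol %), PhI(OAc)2 (2.5 equiv), CH2Cl2, rt
Reagents that add atoms: none
Why: Oxoammonium oxidation picks the primary allylic alcohol over the secondary C6 carbinol, O-6 captures enal 25 as five-membered lactol 26, and this is oxidised on to the lactone (oxidative lactonisation, the chemical copy of C12 acid formation and 6-O-lactonisation); the trans fusion follows from C6 and C7 as set in step 11.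

Step 14
Reactants: 27 the bis(triethylsilyl) ether of the target
Product: 28 CNP0406522.1, (3R,4Z,6R,7R,8R,10R)-3,10-dihydroxy-1-oxogermacra-4,11(13)-dien-12,6-olid-8-yl 3-methylbutanoate
Conditions: HF·pyridine, pyridine, THF, 0 °C to rt
Reagents that add atoms: none
Why: Buffered fluoride-mediated desilylation removes both Et3Si groups without base, so the β-hydroxy ketone, the α-methylene lactone and the ester are not eliminated, added to or migrated, and no stereocentre is touched.

## Compound list
1 | mesityl oxide | CC(=O)C=C(C)C | starting material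
2 | lithium 4-methylpenta-1,3-dien-2-olate | [Li+].C=C([O-])C=C(C)C | intermediate
3 | 4-methyl-2-(triethylsilyloxy)penta-1,3-diene | C=C(O[Si](CC)(CC)CC)C=C(C)C | intermediate
4 | methyl pyruvate | CC(=O)C(=O)OC | starting material
5 | methyl (2R)-2,6-dimethyl-4-oxo-2-(triethylsilyloxy)hept-5-enoate | COC(=O)[C@](C)(O[Si](CC)(CC)CC)CC(=O)C=C(C)C | intermediate
6 | methyl (2R,4R)-4-hydroxy-2,6-dimethyl-2-(triethylsilyloxy)hept-5-enoate | COC(=O)[C@](C)(O[Si](CC)(CC)CC)C[C@@H](O)C=C(C)C | intermediate
7 | (3R,5R)-3-methyl-5-(2-methylprop-1-enyl)-3-(triethylsilyloxy)oxolan-2-one | O=C1[C@](C)(O[Si](CC)(CC)CC)C[C@@H](O1)C=C(C)C | intermediate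
8 | (3R,5R)-5-hydroxy-3,7-dimethyl-3-(triethylsilyloxy)oct-6-en-2-one | CC(=O)[C@](C)(O[Si](CC)(CC)CC)C[C@@H](O)C=C(C)C | intermediate
9 | isovaleryl chloride | CC(C)CC(=O)Cl | starting material
10 | (4R,6R)-2,6-dimethyl-7-oxo-6-(triethylsilyloxy)oct-2-en-4-yl 3-methylbutanoate | CC(=O)[C@](C)(O[Si](CC)(CC)CC)C[C@@H](OC(=O)CC(C)C)C=C(C)C | intermediate
11 | ethyl 2-(diphenoxyphosphoryl)propanoate | CCOC(=O)C(C)P(=O)(Oc1ccccc1)Oc1ccccc1 | starting material
12 | 2,2-dimethoxyacetaldehyde | COC(OC)C=O | starting material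
13 | sodium carbanion of 11 | [Na+].CCOC(=O)[C-](C)P(=O)(Oc1ccccc1)Oc1ccccc1 | intermediate
14 | ethyl (2Z)-4,4-dimethoxy-2-methylbut-2-enoate | COC(OC)/C=C(/C)C(=O)OCC | intermediate
15 | (2Z)-4,4-dimethoxy-2-methylbut-2-en-1-ol | COC(OC)/C=C(/C)CO | intermediate
16 | (2Z)-4,4-dimethoxy-2-methylbut-2-enal | COC(OC)/C=C(/C)C=O | intermediate
17 | diisopinocampheylboron enolate of 10 (C1=C2 enolate) | C=C(OB([C@@H]1C[C@@H]2C[C@H]([C@H]1C)C2(C)C)[C@@H]1C[C@@H]2C[C@H]([C@H]1C)C2(C)C)[C@](C)(O[Si](CC)(CC)CC)C[C@@H](OC(=O)CC(C)C)C=C(C)C | intermediate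
18 | diisopinocampheylboron aldolate of 19 (boron on O-3) | COC(OC)/C=C(/C)[C@H](OB([C@@H]1C[C@@H]2C[C@H]([C@H]1C)C2(C)C)[C@@H]1C[C@@H]2C[C@H]([C@H]1C)C2(C)C)CC(=O)[C@](C)(O[Si](CC)(CC)CC)C[C@@H](OC(=O)CC(C)C)C=C(C)C | intermediate
19 | (4R,6R,9R,10Z)-9-hydroxy-12,12-dimethoxy-2,6,10-trimethyl-7-oxo-6-(triethylsilyloxy)dodeca-2,10-dien-4-yl 3-methylbutanoate | COC(OC)/C=C(/C)[C@H](O)CC(=O)[C@](C)(O[Si](CC)(CC)CC)C[C@@H](OC(=O)CC(C)C)C=C(C)C | intermediate
20 | 2,6-lutidinium triflate at C6 (C6 carries OMe and N-lutidinium, C6 epimers; 3,10-bis-OSiEt3; otherwise as 21) | COC(/C=C(/C)[C@H](O[Si](CC)(CC)CC)CC(=O)[C@](C)(O[Si](CC)(CC)CC)C[C@@H](OC(=O)CC(C)C)C=C(C)C)[n+]1c(C)cccc1C.[O-]S(=O)(=O)C(F)(F)F | intermediate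
21 | (4R,6R,9R,10Z)-2,6,10-trimethyl-7,12-dioxo-6,9-bis(triethylsilyloxy)dodeca-2,10-dien-4-yl 3-methylbutanoate | O=C/C=C(/C)[C@H](O[Si](CC)(CC)CC)CC(=O)[C@](C)(O[Si](CC)(CC)CC)C[C@@H](OC(=O)CC(C)C)C=C(C)C | intermediate
22 | chloro(methyl)aluminium alkoxide of 23 (Al on O-6) | C[Al](Cl)O[C@@H]1/C=C(/C)[C@H](O[Si](CC)(CC)CC)CC(=O)[C@](C)(O[Si](CC)(CC)CC)C[C@@H](OC(=O)CC(C)C)[C@H]1C(C)=C | intermediate
23 | (3R,4Z,6R,7S,8R,10R)-6-hydroxy-1-oxo-3,10-bis(triethylsilyloxy)germacra-4,11(13)-dien-8-yl 3-methylbutanoate | O[C@@H]1/C=C(/C)[C@H](O[Si](CC)(CC)CC)CC(=O)[C@](C)(O[Si](CC)(CC)CC)C[C@@H](OC(=O)CC(C)C)[C@H]1C(C)=C | intermediate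
24 | (3R,4Z,6R,7S,8R,10R)-6,12-dihydroxy-1-oxo-3,10-bis(triethylsilyloxy)germacra-4,11(13)-dien-8-yl 3-methylbutanoate | O[C@@H]1/C=C(/C)[C@H](O[Si](CC)(CC)CC)CC(=O)[C@](C)(O[Si](CC)(CC)CC)C[C@@H](OC(=O)CC(C)C)[C@H]1C(=C)CO | intermediate
25 | 6-hydroxy-12-al (as 24 with CHO at C12) | O[C@@H]1/C=C(/C)[C@H](O[Si](CC)(CC)CC)CC(=O)[C@](C)(O[Si](CC)(CC)CC)C[C@@H](OC(=O)CC(C)C)[C@H]1C(=C)C=O | intermediate
26 | 12,6-lactol of 27 (C12 epimers) | C=C1C(O)O[C@@H]2/C=C(/C)[C@H](O[Si](CC)(CC)CC)CC(=O)[C@](C)(O[Si](CC)(CC)CC)C[C@@H](OC(=O)CC(C)C)[C@@H]12 | intermediate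
27 | 3,10-bis-O-triethylsilyl ether of the target | C=C1C(=O)O[C@@H]2/C=C(/C)[C@H](O[Si](CC)(CC)CC)CC(=O)[C@](C)(O[Si](CC)(CC)CC)C[C@@H](OC(=O)CC(C)C)[C@@H]12 | intermediate
28 | CNP0406522.1 | C=C1C(=O)O[C@@H]2/C=C(/C)[C@H](O)CC(=O)[C@](C)(O)C[C@@H](OC(=O)CC(C)C)[C@@H]12 | target

## Step count and risks
Total step count: 14. Longest linear sequence: 11 (steps 1–5, then 9–14). Steps 6–8 form the three-step side branch.

Steps most likely to fail:

**Step 11 (ene macrocyclisation).**
- What can go wrong:
  - The ring is medium-sized and the alkene is slowed by its allylic ester.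
  - Methyl transfer from aluminium, a five-ring ene closure onto the C1 ketone, ionisation of the allylic ester, or the wrong C7 face can all compete.
- Fallback: it sets out from 21 and comes back at 23.
  - Ene-type chlorination of the prenyl end with NaOCl/CeCl3·7H2O (CH2Cl2/H2O, 0 °C) gives the transposed secondary allylic chloride F1.
  - Slow addition of this chloride to CrCl2 in THF/DMF at high dilution generates the primary allylchromium species.
  - That species adds through C7 to the aldehyde in a closed chair (Nozaki–Hiyama-type allylation, anti-selective, neutral medium) and delivers the same homoallylic alcohol 23.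

**Step 12 (allylic hydroxylation).**
- What can go wrong: oxidation at C7–H or at the C15 methyl, or loss of the allylic silyl ether, may compete.
- Fallback: it sets out from 23 and comes back at 25, and so at 27 under the conditions of step 13.
  - NaOCl/CeCl3·7H2O converts the isopropenyl group into the 2-(chloromethyl)vinyl compound, the primary allylic chloride F2.
  - N-Methylmorpholine N-oxide in MeCN then oxidises it in a Kornblum-type displacement and elimination to hydroxy enal 25.
  - Oxygen thus enters by substitution instead of by a selenium ene reaction.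

**Step 9 (aldol with the Z-enal).**
- What can go wrong: aldehyde 16 may isomerise, the adduct may close onto its cis acetal, and reagent control on a methyl ketone is only moderate.
- Fallback: it sets out from 10 and comes back at 21.
  - Boron enolate 17 is added to commercial, configurationally stable (E)-4,4-dimethoxy-2-methylbut-2-enal to give the E-configured aldol adduct F3, which cannot cyclise.
  - Et3SiOTf/2,6-lutidine and then water give the E-configured enal F4.
  - Irradiation at 350 nm in MeCN (E/Z photoisomerisation of the enal chromophore) gives a photostationary mixture from which 21 is separated while the E isomer is recycled.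
  - The same irradiation rescues any E isomer formed in step 10.

## Further compounds
F1 | step 11 | (4R,6R,9R,10Z)-3-chloro-2,6,10-trimethyl-7,12-dioxo-6,9-bis(triethylsilyloxy)dodeca-1,10-dien-4-yl 3-methylbutanoate (C7 chloride, both epimers) | O=C/C=C(/C)[C@H](O[Si](CC)(CC)CC)CC(=O)[C@](C)(O[Si](CC)(CC)CC)C[C@@H](OC(=O)CC(C)C)C(Cl)C(C)=C
F2 | step 12 | 12-chloro analogue of 24 (CH2Cl in place of CH2OH at C12, 6-OH free) | O[C@@H]1/C=C(/C)[C@H](O[Si](CC)(CC)CC)CC(=O)[C@](C)(O[Si](CC)(CC)CC)C[C@@H](OC(=O)CC(C)C)[C@H]1C(=C)CCl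
F3 | step 9 | (4R,6R,9R,10E)-9-hydroxy-12,12-dimethoxy-2,6,10-trimethyl-7-oxo-6-(triethylsilyloxy)dodeca-2,10-dien-4-yl 3-methylbutanoate | COC(OC)/C=C(\C)[C@H](O)CC(=O)[C@](C)(O[Si](CC)(CC)CC)C[C@@H](OC(=O)CC(C)C)C=C(C)C
F4 | step 9 | (4R,6R,9R,10E)-2,6,10-trimethyl-7,12-dioxo-6,9-bis(triethylsilyloxy)dodeca-2,10-dien-4-yl 3-methylbutanoate | O=C/C=C(\C)[C@H](O[Si](CC)(CC)CC)CC(=O)[C@](C)(O[Si](CC)(CC)CC)C[C@@H](OC(=O)CC(C)C)C=C(C)C
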